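Temperature is the one difference between the two runs you have. The noon flask stands at 80 °C and is the flask asked about, followed further to 25 min. The spring run stands at 75 °C.

all flasks: starting material 0.050 M

| charge | coupling partner | temperature | remark | time |
|---|---|---|---|---|
| noon | 0.060 M | 80 °C | the very flask that is asked about, followed so far |  |
| spring | 0.060 M | 75 °C | run made earlier |  |
| flask | 0.0600 M | 80 °C |  | 25 min |

| run | time / min | first product / % | starting material / % |
|---|---|---|---|
| noon | 1.50 | 24.9 | 56.9 |
| noon | 3.00 | 27.3 | 46.5 |
| noon | 6.00 | 28.2 | 37.6 |
| noon | 10.0 | 29.5 | 30.5 |
| noon | 20.0 | 34.4 | 21.3 |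
| spring | 1.50 | 23.9 | 60.1 |
| spring | 3.00 | 27.9 | 47.5 |
| spring | 6.00 | 28.6 | 39.3 |
| spring | 10.0 | 28.3 | 33.5 |
| spring | 20.0 | 28.9 | 25.6 |

(standard deviation of a reading: 0.5 percentage points)

- the volume of additions can be left aside

- theta: change nothing and wait 12 min more
- epsilon: at 25 min raise the temperature by 15 K, then wait 12 min
- delta: at 25 min add coupling partner, 100 % of the amount charged, then wait 12 min
- eta: at 25 min take out 90 % of the released group then present, then wait 12 min

- first product, in percent of the starting material first charged, at 25 min
- what to do for the largest gain in first product; "none" if nothing gains more than 2 percentage points (theta / epsilon / delta / eta / none)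
- first product present, in percent of the starting material first charged, after theta
- first product present, in percent of the starting material first charged, after eta

Start with the rate. In the noon flask the starting material falls to 56.9 % by 1.50 min, which gives a specific rate of 0.376 min⁻¹: the fraction of the remaining starting material lost per minute, read over that stretch as if it were a pseudo-first-order constant. Between 10.0 min and 20.0 min it reads 0.0359 min⁻¹, so it has slowed about ten times. The plain loss per minute has slowed by a factor of 31.2, and roughly 3.03 of that is simply less starting material.

What slows the specific rate? Write the balance of starting material, the smaller charge. By 20.0 min, 78.7 % of it is gone. Coupling partner was charged at 120 % of it, so one partner for each would leave 41.3 %. If the specific rate goes with the partner present, that is a slowing of 2.91 from the charge to 20.0 min, which is less than the factor read, so something further consumes partner or hinders the step.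

My own reckoning: held at the late rate, the noon flask loses 3.5 percentage points of starting material by 25 min. Late on, first product gained 0.533 per point lost, so I expect about 36.3 % now. In the spring run that gain reads 0.0759, which is smaller, so I would heat.

The forecast gives 36.5 % now, 40 % after theta, 40 % after eta, and chooses epsilon: “Heating looks best, though this is tentative”.

The simulation gives 35.0 %, 36.4 % after theta and 36.4 % after eta. It chooses epsilon, which gains 12 points, against 3.8 points for delta and 1.3 points for theta.

    coupling partner ⇌ dormant form (K = 2.10, k = 0.00630 s⁻¹, Ea = 98.0 kJ mol⁻¹, ΔH = −5.00 kJ mol⁻¹)
    coupling partner + first product → double product + released group (k = 0.0110 M⁻¹ s⁻¹, Ea = 73.0 kJ mol⁻¹)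
    starting material + coupling partner → other mono adduct + released group (k = 0.0590 M⁻¹ s⁻¹, Ea = 52.0 kJ mol⁻¹)
    starting material + coupling partner → first product + released group (k = 0.130 M⁻¹ s⁻¹, Ea = 46.0 kJ mol⁻¹)
    coupling partner + other mono adduct → double product + released group (k = 0.830 M⁻¹ s⁻¹, Ea = 66.0 kJ mol⁻¹)
    first product ⇌ isomer of the product (K = 0.510, k = 0.00400 s⁻¹, Ea = 110 kJ mol⁻¹, ΔH = −77.0 kJ mol⁻¹)
    starting material → decomposition product (k = 3.20 × 10⁻⁶ s⁻¹, Ea = 115 kJ mol⁻¹)
    (constants at 80 °C)

In the asked flask, the specific rate between 12.5 min and 25.0 min is 0.0286 min⁻¹, against the 0.376 min⁻¹ read over the first 1.50 min. The neighbouring flask holds 0.20 M of starting material with the same partner charge. Its mean specific rate over 25.0 min is 0.0123 min⁻¹. There, one partner for each starting material lost would leave 12.2 % of the partner charge, yet the flask holds 0.0262 % of it free and 2.05 × 10⁻⁴ M as dormant form. It ends with 73.6 % of starting material and 11.7 % of first product.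

(The runs were computed with made-up constants, and the scatter is random.)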